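## Retrosynthetic overview

1. The exocyclic C7 methylene comes from a C7 ketone, carried through the synthesis as a benzyl-protected carbinol. The C12 octanoate and C11 carbinol come from syn-dihydroxylation of a C11=C12 alkene. Ring D (oxepane) is closed by the C3 hydroxyl displacing a C16 triflate, and C15 is set by hydroboration of a C14 isopropenyl group.
2. Rings B and C (tetrahydrofuran and cyclohexene) form together in an intramolecular Diels–Alder reaction of an oxonane carrying a C9 dienyl and a C2 enone arm.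
3. Ring A (oxonane) is closed by ring-closing metathesis of a C3-vinyl/C7-allyl diene, followed by hydrogenation.
4. Key bond C2–C3: an intermolecular Evans boron glycolate aldol between the imide carrying the C7–C10 fragment and acetaldehyde sets C2. C3 is then set by chelation-controlled vinylmagnesium addition to the derived methyl ketone.
5. The C7–C10 fragment comes from (S)-butanetriol acetonide by Brown allylation. Ring order: A, then B and C together, then D.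

Numbering used in names: bicyclo[8.4.0]tetradecane C1–C14 (ring fusion C1/C10), ether bridge C2–O–C9 (the oxonane is O1,C2–C9), C15 = CH on C14 bearing C17H3 and C16H2–O (oxepane oxygen between C3 and C16), C18 = CH3 on C3, C19 = CH2 on C7, C20 = CH3 on C11. Hep = (2S,4S)-4-(benzyloxy)-1-(4-methoxybenzyloxy)hept-6-en-2-yl (hept C2 = skeleton C9, hept C4 = skeleton C7).

## Route

Step 1
Reactants: 1 (S)-2-(2,2-dimethyl-1,3-dioxolan-4-yl)ethanol
Product: 2 (S)-2-(2,2-dimethyl-1,3-dioxolan-4-yl)acetaldehyde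
Conditions: TEMPO (cat.), PhI(OAc)2, CH2Cl2, 23 °C
Reagents that add atoms: none
Why: TEMPO/oxoammonium oxidation of the primary alcohol stops at the aldehyde under near-neutral conditions, so the acetonide and the stereocentre are untouched.

Step 2
Reactants: 2 (S)-2-(2,2-dimethyl-1,3-dioxolan-4-yl)acetaldehyde
Product: 3 (2S)-1-[(4S)-2,2-dimethyl-1,3-dioxolan-4-yl]pent-4-en-2-ol
Conditions: (−)-Ipc2B(allyl), Et2O, −78 °C; then NaOH, H2O2, 0 °C
Reagents that add atoms: (−)-B-allyldiisopinocampheylborane, C=CCB([C@@H]1C[C@@H]2C[C@H]([C@H]1C)C2(C)C)[C@@H]1C[C@@H]2C[C@H]([C@H]1C)C2(C)C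
Why: Brown asymmetric allylboration delivers allyl to the Si face through a chair transition state and sets C7 as (S) under reagent control; this centre is only a defined protecting-group site and is erased as the ketone in step 29.

Step 3
Reactants: 3 (2S)-1-[(4S)-2,2-dimethyl-1,3-dioxolan-4-yl]pent-4-en-2-ol
Product: 4 (4S)-4-[(2S)-2-(benzyloxy)pent-4-enyl]-2,2-dimethyl-1,3-dioxolane
Conditions: NaH, BnBr, Bu4NI (cat.), THF, 0 → 23 °C
Reagents that add atoms: benzyl bromide, BrCc1ccccc1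
Why: Williamson etherification gives a C7 ether that cannot migrate in the later NaH step and is removed by hydrogenolysis only when no alkene is left.

Step 4
Reactants: 4 (4S)-4-[(2S)-2-(benzyloxy)pent-4-enyl]-2,2-dimethyl-1,3-dioxolane
Product: 5 (2S,4S)-4-(benzyloxy)hept-6-ene-1,2-diol
Conditions: AcOH/H2O (4:1), 40 °C
Reagents that add atoms: none
Why: Acid-catalysed acetal hydrolysis frees the 1,2-diol while the benzyl ether, the alkene and both stereocentres stay intact.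

Step 5
Reactants: 5 (2S,4S)-4-(benzyloxy)hept-6-ene-1,2-diol
Product: 7 (2S,4S)-4-(benzyloxy)-1-(4-methoxybenzyloxy)hept-6-en-2-ol, via stannylene acetal 6 (not isolated)
Conditions: Bu2SnO, PhMe, reflux (−H2O); then 4-MeOC6H4CH2Cl, Bu4NI, 100 °C
Reagents that add atoms: 4-methoxybenzyl chloride, COc1ccc(CCl)cc1
Why: Stannylene-acetal activation makes the primary oxygen the more nucleophilic one, so regioselective O-alkylation protects C10–O and leaves the C9 hydroxyl free.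

Step 6
Reactants: 7 (2S,4S)-4-(benzyloxy)-1-(4-methoxybenzyloxy)hept-6-en-2-ol
Product: 8 2-(Hep-oxy)acetic acid
Conditions: NaH (3 equiv), BrCH2CO2H, THF, 0 → 23 °C; then aq. HCl
Reagents that add atoms: bromoacetic acid, OC(=O)CBr
Why: Williamson etherification of the secondary alkoxide with sodium bromoacetate puts the glycolate unit (future C2 and C1) on the C9 oxygen without touching C9.

Step 7
Reactants: 8 2-(Hep-oxy)acetic acid
Product: 10 (4R)-4-benzyl-3-[2-(Hep-oxy)acetyl]oxazolidin-2-one, via mixed pivalic anhydride 9 (not isolated)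
Conditions: t-BuCOCl, Et3N, THF, −20 °C; then (R)-4-benzyloxazolidin-2-one, LiCl, 23 °C
Reagents that add atoms: (R)-4-benzyloxazolidin-2-one, O=C1N[C@H](Cc2ccccc2)CO1
Why: N-acylation of the oxazolidinone through the mixed anhydride is mild enough to leave both ethers and the alkene alone.

Step 8
Reactants: 10 (4R)-4-benzyl-3-[2-(Hep-oxy)acetyl]oxazolidin-2-one, 11 acetaldehyde
Product: 12 (4R)-4-benzyl-3-[(2R,3S)-2-(Hep-oxy)-3-hydroxybutanoyl]oxazolidin-2-one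
Conditions: Bu2BOTf, Et3N, CH2Cl2, −78 → 0 °C; 11, −78 → 0 °C; then pH 7 buffer, MeOH, H2O2
Reagents that add atoms: none
Why: Evans syn boron aldol: the Z-boron enolate of the glycolyl imide adds to acetaldehyde through a Zimmerman–Traxler chair on the face opposite the auxiliary benzyl group, which sets C2 as (R) (the target C2 geometry) and C3 as (S) and joins the C7–C10 glycolate fragment to the C3/C18 unit.

Step 9
Reactants: 12 (4R)-4-benzyl-3-[(2R,3S)-2-(Hep-oxy)-3-hydroxybutanoyl]oxazolidin-2-one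
Product: 13 (2S,3S)-2-(Hep-oxy)butane-1,3-diol
Conditions: LiBH4, MeOH (1 equiv), THF, 0 °C
Reagents that add atoms: none
Why: Reductive cleavage of the imide releases the C1 primary alcohol and the recoverable auxiliary without epimerising C2.

Step 10
Reactants: 13 (2S,3S)-2-(Hep-oxy)butane-1,3-diol
Product: 14 (2S,3S)-3-(Hep-oxy)-4-(tert-butyldiphenylsilyloxy)butan-2-ol
Conditions: t-BuPh2SiCl, imidazole, CH2Cl2, 0 °C
Reagents that add atoms: tert-butyl(chloro)diphenylsilane, CC(C)(C)[Si](Cl)(c1ccccc1)c1ccccc1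
Why: Silylation with the bulky chloride is selective for the primary C1 hydroxyl and gives a non-chelating ether for step 12.

Step 11
Reactants: 14 (2S,3S)-3-(Hep-oxy)-4-(tert-butyldiphenylsilyloxy)butan-2-ol
Product: 15 (3S)-3-(Hep-oxy)-4-(tert-butyldiphenylsilyloxy)butan-2-one
Conditions: Dess–Martin periodinane, pyridine, CH2Cl2, 0 → 23 °C
Reagents that add atoms: none
Why: Dess–Martin oxidation gives the methyl ketone under buffered conditions that do not epimerise the α-alkoxy centre C2.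

Step 12
Reactants: 15 (3S)-3-(Hep-oxy)-4-(tert-butyldiphenylsilyloxy)butan-2-one
Product: 16 (3S,4S)-4-(Hep-oxy)-5-(tert-butyldiphenylsilyloxy)-3-methylpent-1-en-3-ol
Conditions: CH2=CHMgBr, MgBr2·OEt2, CH2Cl2/THF, −78 °C
Reagents that add atoms: vinylmagnesium bromide, C=C[Mg]Br
Why: Cram-chelate controlled Grignard addition: magnesium bridges the ketone oxygen and the C2 ether oxygen and vinyl adds from the face bearing H-2, which sets quaternary C3 as (S) with methyl and vinyl placed as in the target.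

Step 13
Reactants: 16 (3S,4S)-4-(Hep-oxy)-5-(tert-butyldiphenylsilyloxy)-3-methylpent-1-en-3-ol
Product: 17 (2S,3S,7S,9S,4Z)-7-(benzyloxy)-2-[(tert-butyldiphenylsilyloxy)methyl]-9-[(4-methoxybenzyloxy)methyl]-3-methyl-2,3,6,7,8,9-hexahydrooxonin-3-ol
Conditions: [RuCl2(=CHPh)(H2IMes)(PCy3)] (second-generation Grubbs catalyst, 10 mol %), CH2Cl2 (2 mM), 40 °C
Reagents that add atoms: none
Why: Ring-closing metathesis of the vinyl carbinol and the allyl group closes the nine-membered ether as its Z-alkene, helped by the gauche preference of the oxygen-flanked chain and the free allylic hydroxyl.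

Step 14
Reactants: 17 (2S,3S,7S,9S,4Z)-7-(benzyloxy)-2-[(tert-butyldiphenylsilyloxy)methyl]-9-[(4-methoxybenzyloxy)methyl]-3-methyl-2,3,6,7,8,9-hexahydrooxonin-3-ol
Product: 18 (2S,3S,7S,9S)-7-(benzyloxy)-2-[(tert-butyldiphenylsilyloxy)methyl]-9-[(4-methoxybenzyloxy)methyl]-3-methyloxonan-3-ol
Conditions: H2 (1 atm), [Ir(cod)(PCy3)(py)]PF6 (5 mol %), CH2Cl2, 23 °C
Reagents that add atoms: none
Why: Hydroxyl-directed homogeneous hydrogenation saturates the ring alkene and leaves the benzyl and 4-methoxybenzyl ethers untouched.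

Step 15
Reactants: 18 (2S,3S,7S,9S)-7-(benzyloxy)-2-[(tert-butyldiphenylsilyloxy)methyl]-9-[(4-methoxybenzyloxy)methyl]-3-methyloxonan-3-ol
Product: 19 (2S,3S,7S,9S)-7-(benzyloxy)-2-[(tert-butyldiphenylsilyloxy)methyl]-9-[(4-methoxybenzyloxy)methyl]-3-methyl-3-(triethylsilyloxy)oxonane
Conditions: Et3SiOTf, 2,6-lutidine, CH2Cl2, −78 → 0 °C
Reagents that add atoms: triethylsilyl trifluoromethanesulfonate, CC[Si](CC)(CC)OS(=O)(=O)C(F)(F)F
Why: Silylation with the reactive triflate caps the hindered tertiary C3 hydroxyl so that it cannot form a bridged lactol with the C10 aldehyde of step 17.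

Step 16
Reactants: 19 (2S,3S,7S,9S)-7-(benzyloxy)-2-[(tert-butyldiphenylsilyloxy)methyl]-9-[(4-methoxybenzyloxy)methyl]-3-methyl-3-(triethylsilyloxy)oxonane
Product: 20 [(2S,3S,7S,9S)-7-(benzyloxy)-2-[(tert-butyldiphenylsilyloxy)methyl]-3-methyl-3-(triethylsilyloxy)oxonan-9-yl]methanol
Conditions: DDQ, CH2Cl2/pH 7 buffer, 0 °C
Reagents that add atoms: none
Why: Oxidative cleavage of the electron-rich 4-methoxybenzyl ether frees the C10 hydroxyl while the benzyl ether and both silyl ethers survive.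

Step 17
Reactants: 20 [(2S,3S,7S,9S)-7-(benzyloxy)-2-[(tert-butyldiphenylsilyloxy)methyl]-3-methyl-3-(triethylsilyloxy)oxonan-9-yl]methanol
Product: 21 (2S,3S,7S,9S)-7-(benzyloxy)-2-[(tert-butyldiphenylsilyloxy)methyl]-3-methyl-3-(triethylsilyloxy)oxonane-9-carbaldehyde
Conditions: Dess–Martin periodinane, pyridine, CH2Cl2, 0 → 23 °C
Reagents that add atoms: none
Why: Dess–Martin oxidation gives the α-alkoxy aldehyde without epimerising C9.

Step 18
Reactants: 21 (2S,3S,7S,9S)-7-(benzyloxy)-2-[(tert-butyldiphenylsilyloxy)methyl]-3-methyl-3-(triethylsilyloxy)oxonane-9-carbaldehyde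
Product: 22 (2E)-3-[(2S,3S,7S,9S)-7-(benzyloxy)-2-[(tert-butyldiphenylsilyloxy)methyl]-3-methyl-3-(triethylsilyloxy)oxonan-9-yl]-2-methylprop-2-enal
Conditions: Ph3P=C(CH3)CHO, PhMe, 80 °C
Reagents that add atoms: 2-(triphenylphosphoranylidene)propanal, CC(C=O)=P(c1ccccc1)(c1ccccc1)c1ccccc1
Why: Wittig olefination with the stabilised ylide gives the E-configured 2-methyl enal (C10=C11) under neutral conditions.

Step 19
Reactants: 22 (2E)-3-[(2S,3S,7S,9S)-7-(benzyloxy)-2-[(tert-butyldiphenylsilyloxy)methyl]-3-methyl-3-(triethylsilyloxy)oxonan-9-yl]-2-methylprop-2-enal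
Product: 23 (2S,3S,7S,9S)-7-(benzyloxy)-2-[(tert-butyldiphenylsilyloxy)methyl]-3-methyl-9-[(1E)-2-methylbuta-1,3-dien-1-yl]-3-(triethylsilyloxy)oxonane
Conditions: Ph3PCH3Br, KOtBu, THF, 0 °C
Reagents that add atoms: methyltriphenylphosphonium bromide, C[P+](c1ccccc1)(c1ccccc1)c1ccccc1.[Br-]
Why: Wittig methylenation of the enal completes the E-2-methylbuta-1,3-diene that becomes C10–C13.

Step 20
Reactants: 23 (2S,3S,7S,9S)-7-(benzyloxy)-2-[(tert-butyldiphenylsilyloxy)methyl]-3-methyl-9-[(1E)-2-methylbuta-1,3-dien-1-yl]-3-(triethylsilyloxy)oxonane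
Product: 24 (2S,3S,7S,9S)-7-(benzyloxy)-2-(hydroxymethyl)-3-methyl-9-[(1E)-2-methylbuta-1,3-dien-1-yl]oxonan-3-ol
Conditions: Bu4NF, THF, 0 → 23 °C
Reagents that add atoms: none
Why: Fluoride-mediated desilylation removes the primary silyl ether and the tertiary triethylsilyl ether in one operation while the benzyl ether and the diene are inert.

Step 21
Reactants: 24 (2S,3S,7S,9S)-7-(benzyloxy)-2-(hydroxymethyl)-3-methyl-9-[(1E)-2-methylbuta-1,3-dien-1-yl]oxonan-3-ol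
Product: 25 (2R,3S,7S,9S)-7-(benzyloxy)-3-hydroxy-3-methyl-9-[(1E)-2-methylbuta-1,3-dien-1-yl]oxonane-2-carbaldehyde
Conditions: Dess–Martin periodinane, pyridine, CH2Cl2, 0 °C
Reagents that add atoms: none
Why: Dess–Martin oxidation acts only on the primary C1 hydroxyl (the tertiary C3 hydroxyl cannot be oxidised) and tolerates the diene; the descriptor at C2 changes by priority only.

Step 22
Reactants: 25 (2R,3S,7S,9S)-7-(benzyloxy)-3-hydroxy-3-methyl-9-[(1E)-2-methylbuta-1,3-dien-1-yl]oxonane-2-carbaldehyde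
Product: 27 1-[(1R,2S,3S,7S,9S,10S,14R)-7-(benzyloxy)-2,9-epoxy-3-hydroxy-3,11-dimethylbicyclo[8.4.0]tetradec-11-en-14-yl]ethanone, via enone 26 (not isolated)
Conditions: Ph3P=CHC(O)CH3, PhMe, 23 → 80 °C
Reagents that add atoms: 1-(triphenylphosphoranylidene)propan-2-one, CC(=O)C=P(c1ccccc1)(c1ccccc1)c1ccccc1
Why: Wittig olefination gives the E-enone, which undergoes an intramolecular Diels–Alder reaction on the face of the forming tetrahydrofuran away from the bridging oxonane chain, setting C1, C10 and C14 (cis ring fusion, H-1 trans to H-2, acetyl trans to C2), as is well established for the corresponding oxonene-tethered trienes.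

Step 23
Reactants: 27 1-[(1R,2S,3S,7S,9S,10S,14R)-7-(benzyloxy)-2,9-epoxy-3-hydroxy-3,11-dimethylbicyclo[8.4.0]tetradec-11-en-14-yl]ethanone
Product: 28 (1S,2S,3S,7S,9S,10S,14R)-7-(benzyloxy)-2,9-epoxy-3,11-dimethyl-14-(prop-1-en-2-yl)bicyclo[8.4.0]tetradec-11-en-3-ol
Conditions: Ph3PCH3Br, KOtBu (excess), THF, 0 → 23 °C
Reagents that add atoms: methyltriphenylphosphonium bromide, C[P+](c1ccccc1)(c1ccccc1)c1ccccc1.[Br-]
Why: Wittig methylenation converts the C14 acetyl group into the isopropenyl group without touching the trisubstituted ring alkene.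

Step 24
Reactants: 28 (1S,2S,3S,7S,9S,10S,14R)-7-(benzyloxy)-2,9-epoxy-3,11-dimethyl-14-(prop-1-en-2-yl)bicyclo[8.4.0]tetradec-11-en-3-ol
Product: 30 (1S,2S,3S,7S,9S,10S,14S)-7-(benzyloxy)-2,9-epoxy-14-[(2R)-1-hydroxypropan-2-yl]-3,11-dimethylbicyclo[8.4.0]tetradec-11-en-3-ol, via B-alkyl-9-BBN adduct 29 (not isolated)
Conditions: 9-BBN, THF, 0 → 23 °C; then NaOH, H2O2, 0 °C
Reagents that add atoms: hydrogen peroxide, OO
Why: Hydroboration–oxidation with bulky 9-BBN reacts only at the 1,1-disubstituted alkene and adds anti to the larger C1 branch in the conformer with H-14 eclipsing the alkene, which sets C15 as (R).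

Step 25
Reactants: 30 (1S,2S,3S,7S,9S,10S,14S)-7-(benzyloxy)-2,9-epoxy-14-[(2R)-1-hydroxypropan-2-yl]-3,11-dimethylbicyclo[8.4.0]tetradec-11-en-3-ol
Product: 32 (1S,2S,3S,7S,9S,10S,14S,15R)-7-(benzyloxy)-2,9:3,16-diepoxy-tetracycle with C11=C12, via primary triflate 31 (not isolated)
Conditions: Tf2O, 2,6-lutidine, CH2Cl2, −78 → 0 °C
Reagents that add atoms: none
Why: Selective triflation of the primary hydroxyl followed by intramolecular Williamson-type displacement by the tertiary C3 hydroxyl (7-exo-tet) closes the oxepane without affecting any stereocentre.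

Step 26
Reactants: 32 (1S,2S,3S,7S,9S,10S,14S,15R)-7-(benzyloxy)-2,9:3,16-diepoxy-tetracycle with C11=C12
Product: 33 (1S,2S,3S,7S,9S,10R,11R,12S,14S,15R)-7-(benzyloxy)-2,9:3,16-diepoxy-tetracycle-11,12-diol
Conditions: OsO4 (5 mol %), NMO, acetone/H2O, 23 °C
Reagents that add atoms: osmium tetroxide, O=[Os](=O)(=O)=O; N-methylmorpholine N-oxide, C[N+]1([O-])CCOCC1; water, O
Why: Upjohn dihydroxylation adds syn to the only alkene from the convex face opposite the tetrahydrofuran ring, setting C11 (R) and C12 (S) as the cis diol.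

Step 27
Reactants: 33 (1S,2S,3S,7S,9S,10R,11R,12S,14S,15R)-7-(benzyloxy)-2,9:3,16-diepoxy-tetracycle-11,12-diol
Product: 34 12-octanoate of 33 (7-benzyloxy-11-hydroxy-12-octanoyloxy tetracycle)
Conditions: (n-C7H15CO)2O, Et3N, DMAP (cat.), CH2Cl2, 0 → 23 °C
Reagents that add atoms: octanoic anhydride, CCCCCCCC(=O)OC(=O)CCCCCCC
Why: DMAP-catalysed acyl transfer esterifies the secondary C12 hydroxyl while the tertiary C11 hydroxyl is too hindered to react.

Step 28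
Reactants: 34 12-octanoate of 33 (7-benzyloxy-11-hydroxy-12-octanoyloxy tetracycle)
Product: 35 (7S)-7,11-dihydroxy-12-octanoyloxy tetracycle
Conditions: H2 (1 atm), Pd(OH)2/C, EtOAc, 23 °C
Reagents that add atoms: none
Why: Hydrogenolysis cleaves the benzyl ether cleanly because no alkene is present at this stage; the ester, the ethers and the tertiary alcohol are inert.

Step 29
Reactants: 35 (7S)-7,11-dihydroxy-12-octanoyloxy tetracycle
Product: 36 11-hydroxy-12-octanoyloxy-7-oxo tetracycle (1S,2S,3S,9S,10R,11R,12S,14S,15R)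
Conditions: Dess–Martin periodinane, pyridine, CH2Cl2, 23 °C
Reagents that add atoms: none
Why: Dess–Martin oxidation converts the C7 carbinol into the ketone and removes the auxiliary C7 stereocentre; the tertiary alcohol and the ester are unaffected.

Step 30
Reactants: 36 11-hydroxy-12-octanoyloxy-7-oxo tetracycle (1S,2S,3S,9S,10R,11R,12S,14S,15R)
Product: 37 target CNP0286133.1 (1S,2S,3S,9S,10R,11R,12S,14S,15R)
Conditions: Zn, CH2Br2, TiCl4 (pre-formed reagent), THF/CH2Cl2, 0 → 23 °C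
Reagents that add atoms: dibromomethane, BrCBr
Why: Takai–Lombardo methylenation with the non-basic gem-dimetallic reagent converts the enolisable β-alkoxy ketone into the exocyclic alkene without β-elimination, acyl migration or attack on the ester.

## Compound list

1 | (S)-2-(2,2-dimethyl-1,3-dioxolan-4-yl)ethanol | OCC[C@H]1COC(C)(C)O1 | starting material
2 | (S)-2-(2,2-dimethyl-1,3-dioxolan-4-yl)acetaldehyde | O=CC[C@H]1COC(C)(C)O1 | intermediate
3 | (2S)-1-[(4S)-2,2-dimethyl-1,3-dioxolan-4-yl]pent-4-en-2-ol | C=CC[C@H](O)C[C@H]1COC(C)(C)O1 | intermediate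
4 | (4S)-4-[(2S)-2-(benzyloxy)pent-4-enyl]-2,2-dimethyl-1,3-dioxolane | C=CC[C@H](OCc1ccccc1)C[C@H]2COC(C)(C)O2 | intermediate
5 | (2S,4S)-4-(benzyloxy)hept-6-ene-1,2-diol | C=CC[C@H](OCc1ccccc1)C[C@H](O)CO | intermediate
6 | (4S)-4-[(2S)-2-(benzyloxy)pent-4-enyl]-2,2-dibutyl-1,3,2-dioxastannolane | C=CC[C@H](OCc1ccccc1)C[C@H]2CO[Sn](CCCC)(CCCC)O2 | intermediate (not isolated)
7 | (2S,4S)-4-(benzyloxy)-1-(4-methoxybenzyloxy)hept-6-en-2-ol | C=CC[C@H](OCc1ccccc1)C[C@H](O)COCc2ccc(OC)cc2 | intermediate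
8 | 2-(Hep-oxy)acetic acid | C=CC[C@H](OCc1ccccc1)C[C@H](OCC(=O)O)COCc2ccc(OC)cc2 | intermediate
9 | 2-(Hep-oxy)acetic pivalic anhydride | C=CC[C@H](OCc1ccccc1)C[C@H](OCC(=O)OC(=O)C(C)(C)C)COCc2ccc(OC)cc2 | intermediate (not isolated)
10 | (4R)-4-benzyl-3-[2-(Hep-oxy)acetyl]oxazolidin-2-one | C=CC[C@H](OCc1ccccc1)C[C@H](OCC(=O)N2[C@H](Cc3ccccc3)COC2=O)COCc4ccc(OC)cc4 | intermediate
11 | acetaldehyde | CC=O | starting material
12 | (4R)-4-benzyl-3-[(2R,3S)-2-(Hep-oxy)-3-hydroxybutanoyl]oxazolidin-2-one | C=CC[C@H](OCc1ccccc1)C[C@H](O[C@H]([C@H](C)O)C(=O)N2[C@H](Cc3ccccc3)COC2=O)COCc4ccc(OC)cc4 | intermediate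
13 | (2S,3S)-2-(Hep-oxy)butane-1,3-diol | C=CC[C@H](OCc1ccccc1)C[C@H](O[C@H]([C@H](C)O)CO)COCc2ccc(OC)cc2 | intermediate
14 | (2S,3S)-3-(Hep-oxy)-4-(tert-butyldiphenylsilyloxy)butan-2-ol | C=CC[C@H](OCc1ccccc1)C[C@H](O[C@H]([C@H](C)O)CO[Si](c2ccccc2)(c3ccccc3)C(C)(C)C)COCc4ccc(OC)cc4 | intermediate
15 | (3S)-3-(Hep-oxy)-4-(tert-butyldiphenylsilyloxy)butan-2-one | C=CC[C@H](OCc1ccccc1)C[C@H](O[C@H](C(C)=O)CO[Si](c2ccccc2)(c3ccccc3)C(C)(C)C)COCc4ccc(OC)cc4 | intermediate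
16 | (3S,4S)-4-(Hep-oxy)-5-(tert-butyldiphenylsilyloxy)-3-methylpent-1-en-3-ol | C=CC[C@H](OCc1ccccc1)C[C@H](O[C@H]([C@@](C)(O)C=C)CO[Si](c2ccccc2)(c3ccccc3)C(C)(C)C)COCc4ccc(OC)cc4 | intermediate
17 | (2S,3S,7S,9S,4Z)-7-(benzyloxy)-2-[(tert-butyldiphenylsilyloxy)methyl]-9-[(4-methoxybenzyloxy)methyl]-3-methyl-2,3,6,7,8,9-hexahydrooxonin-3-ol | CC(C)(C)[Si](c1ccccc1)(c2ccccc2)OC[C@@H]3O[C@H](COCc4ccc(OC)cc4)C[C@@H](OCc5ccccc5)C/C=C\[C@]3(C)O | intermediate
18 | (2S,3S,7S,9S)-7-(benzyloxy)-2-[(tert-butyldiphenylsilyloxy)methyl]-9-[(4-methoxybenzyloxy)methyl]-3-methyloxonan-3-ol | CC(C)(C)[Si](c1ccccc1)(c2ccccc2)OC[C@@H]3O[C@H](COCc4ccc(OC)cc4)C[C@@H](OCc5ccccc5)CCC[C@]3(C)O | intermediate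
19 | (2S,3S,7S,9S)-7-(benzyloxy)-2-[(tert-butyldiphenylsilyloxy)methyl]-9-[(4-methoxybenzyloxy)methyl]-3-methyl-3-(triethylsilyloxy)oxonane | CC(C)(C)[Si](c1ccccc1)(c2ccccc2)OC[C@@H]3O[C@H](COCc4ccc(OC)cc4)C[C@@H](OCc5ccccc5)CCC[C@]3(C)O[Si](CC)(CC)CC | intermediate
20 | [(2S,3S,7S,9S)-7-(benzyloxy)-2-[(tert-butyldiphenylsilyloxy)methyl]-3-methyl-3-(triethylsilyloxy)oxonan-9-yl]methanol | CC(C)(C)[Si](c1ccccc1)(c2ccccc2)OC[C@@H]3O[C@H](CO)C[C@@H](OCc4ccccc4)CCC[C@]3(C)O[Si](CC)(CC)CC | intermediate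
21 | (2S,3S,7S,9S)-7-(benzyloxy)-2-[(tert-butyldiphenylsilyloxy)methyl]-3-methyl-3-(triethylsilyloxy)oxonane-9-carbaldehyde | CC(C)(C)[Si](c1ccccc1)(c2ccccc2)OC[C@@H]3O[C@H](C=O)C[C@@H](OCc4ccccc4)CCC[C@]3(C)O[Si](CC)(CC)CC | intermediate
22 | (2E)-3-[(2S,3S,7S,9S)-7-(benzyloxy)-2-[(tert-butyldiphenylsilyloxy)methyl]-3-methyl-3-(triethylsilyloxy)oxonan-9-yl]-2-methylprop-2-enal | CC(C)(C)[Si](c1ccccc1)(c2ccccc2)OC[C@@H]3O[C@H](/C=C(\C)C=O)C[C@@H](OCc4ccccc4)CCC[C@]3(C)O[Si](CC)(CC)CC | intermediate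
23 | (2S,3S,7S,9S)-7-(benzyloxy)-2-[(tert-butyldiphenylsilyloxy)methyl]-3-methyl-9-[(1E)-2-methylbuta-1,3-dien-1-yl]-3-(triethylsilyloxy)oxonane | CC(C)(C)[Si](c1ccccc1)(c2ccccc2)OC[C@@H]3O[C@H](/C=C(\C)C=C)C[C@@H](OCc4ccccc4)CCC[C@]3(C)O[Si](CC)(CC)CC | intermediate
24 | (2S,3S,7S,9S)-7-(benzyloxy)-2-(hydroxymethyl)-3-methyl-9-[(1E)-2-methylbuta-1,3-dien-1-yl]oxonan-3-ol | OC[C@@H]1O[C@H](/C=C(\C)C=C)C[C@@H](OCc2ccccc2)CCC[C@]1(C)O | intermediate
25 | (2R,3S,7S,9S)-7-(benzyloxy)-3-hydroxy-3-methyl-9-[(1E)-2-methylbuta-1,3-dien-1-yl]oxonane-2-carbaldehyde | O=C[C@@H]1O[C@H](/C=C(\C)C=C)C[C@@H](OCc2ccccc2)CCC[C@]1(C)O | intermediate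
26 | (3E)-4-[(2S,3S,7S,9S)-7-(benzyloxy)-3-hydroxy-3-methyl-9-[(1E)-2-methylbuta-1,3-dien-1-yl]oxonan-2-yl]but-3-en-2-one | CC(=O)/C=C/[C@@H]1O[C@H](/C=C(\C)C=C)C[C@@H](OCc2ccccc2)CCC[C@]1(C)O | intermediate (not isolated)
27 | 1-[(1R,2S,3S,7S,9S,10S,14R)-7-(benzyloxy)-2,9-epoxy-3-hydroxy-3,11-dimethylbicyclo[8.4.0]tetradec-11-en-14-yl]ethanone | O(Cc1ccccc1)[C@H]2CCC[C@](C)(O)[C@H]3O[C@@H](C2)[C@@H]4C(C)=CC[C@@H](C(C)=O)[C@H]34 | intermediate
28 | (1S,2S,3S,7S,9S,10S,14R)-7-(benzyloxy)-2,9-epoxy-3,11-dimethyl-14-(prop-1-en-2-yl)bicyclo[8.4.0]tetradec-11-en-3-ol | O(Cc1ccccc1)[C@H]2CCC[C@](C)(O)[C@H]3O[C@@H](C2)[C@@H]4C(C)=CC[C@@H](C(C)=C)[C@H]34 | intermediate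
29 | C16 B-alkyl-9-borabicyclo[3.3.1]nonane adduct of 28 (15S) | O(Cc1ccccc1)[C@H]2CCC[C@](C)(O)[C@H]3O[C@@H](C2)[C@@H]4C(C)=CC[C@@H]([C@@H](C)CB5C6CCCC5CCC6)[C@H]34 | intermediate (not isolated)
30 | (1S,2S,3S,7S,9S,10S,14S)-7-(benzyloxy)-2,9-epoxy-14-[(2R)-1-hydroxypropan-2-yl]-3,11-dimethylbicyclo[8.4.0]tetradec-11-en-3-ol | O(Cc1ccccc1)[C@H]2CCC[C@](C)(O)[C@H]3O[C@@H](C2)[C@@H]4C(C)=CC[C@@H]([C@@H](C)CO)[C@H]34 | intermediate
31 | C16 trifluoromethanesulfonate of 30 | O(Cc1ccccc1)[C@H]2CCC[C@](C)(O)[C@H]3O[C@@H](C2)[C@@H]4C(C)=CC[C@@H]([C@@H](C)COS(=O)(=O)C(F)(F)F)[C@H]34 | intermediate (not isolated)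
32 | (1S,2S,3S,7S,9S,10S,14S,15R)-7-(benzyloxy)-2,9:3,16-diepoxy-tetracycle with C11=C12 | O(Cc1ccccc1)[C@H]2CCC[C@]3(C)OC[C@H](C)[C@@H]4CC=C(C)[C@@H]5[C@H]4[C@@H]3O[C@H]5C2 | intermediate
33 | (1S,2S,3S,7S,9S,10R,11R,12S,14S,15R)-7-(benzyloxy)-2,9:3,16-diepoxy-tetracycle-11,12-diol | O(Cc1ccccc1)[C@H]2CCC[C@]3(C)OC[C@H](C)[C@@H]4C[C@H](O)[C@](C)(O)[C@@H]5[C@H]4[C@@H]3O[C@H]5C2 | intermediate
34 | 12-octanoate of 33 (7-benzyloxy-11-hydroxy-12-octanoyloxy tetracycle) | O(Cc1ccccc1)[C@H]2CCC[C@]3(C)OC[C@H](C)[C@@H]4C[C@H](OC(=O)CCCCCCC)[C@](C)(O)[C@@H]5[C@H]4[C@@H]3O[C@H]5C2 | intermediate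
35 | (7S)-7,11-dihydroxy-12-octanoyloxy tetracycle | O[C@H]1CCC[C@]2(C)OC[C@H](C)[C@@H]3C[C@H](OC(=O)CCCCCCC)[C@](C)(O)[C@@H]4[C@H]3[C@@H]2O[C@H]4C1 | intermediate
36 | 11-hydroxy-12-octanoyloxy-7-oxo tetracycle (1S,2S,3S,9S,10R,11R,12S,14S,15R) | O=C1CCC[C@]2(C)OC[C@H](C)[C@@H]3C[C@H](OC(=O)CCCCCCC)[C@](C)(O)[C@@H]4[C@H]3[C@@H]2O[C@H]4C1 | intermediate
37 | CNP0286133.1, (1S,2S,3S,9S,10R,11R,12S,14S,15R)-11-hydroxy-7(19)-methylene-2,9:3,16-diepoxy tetracycle 12-octanoate | C=C1CCC[C@]2(C)OC[C@H](C)[C@@H]3C[C@H](OC(=O)CCCCCCC)[C@](C)(O)[C@@H]4[C@H]3[C@@H]2O[C@H]4C1 | target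

## Step count and risk

Total steps: 30. Longest linear sequence: 30 steps (fully linear from 1).

The three steps most likely to fail:

Step 13 (ring closure onto a vinyl group on a fully substituted carbon). Fallback by relay metathesis: it sets out from ketone 15, which is treated with (E)-3-(allyloxy)prop-1-enylmagnesium bromide (from the vinyl iodide, t-BuLi, then MgBr2·OEt2; same chelate control) to give the relay dienyl carbinol F1. With the same ruthenium catalyst the unhindered allyl ether is loaded first, 2,5-dihydrofuran is expelled, and the carbene so placed on C4 closes onto the C7 allyl group. The sequence comes back to the route at oxonene 17.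

Step 22 (cycloaddition on the flexible saturated oxonane, for which rate and facial selectivity are less secure than for an oxonene). Fallback by keeping the ring alkene as a conformational lock: it sets out from oxonene 17, which skips step 14 and is taken through the operations of steps 15 to 22. These give in turn the triethylsilyl ether F2, the C10 alcohol F3, the C10 aldehyde F4, the enal F5, the diene F6, the diol F7, the C1 aldehyde F8, the enone F9 (not isolated) and the unsaturated cycloadduct F10. Diimide (TsNHNH2, NaOAc, DME/H2O, 85 °C) then reduces only the cis-disubstituted ring alkene of F10, and the sequence comes back to the route at ketone 27.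

Step 24 (substrate-controlled diastereoselectivity at C15). Fallback by catalyst control: it sets out from ketone 27, which is converted with KN(SiMe3)2 and PhNTf2 into the enol triflate F11. Carbonylation (Pd(PPh3)4, CO, MeOH, Et3N, DMF) gives the acrylate ester F12, and reduction with i-Bu2AlH gives the 2-substituted allylic alcohol F13. Hydroxyl-directed asymmetric hydrogenation of F13 with Ru(OAc)2(BINAP) as a single enantiomer (whichever gives 15R) sets C15, and the sequence comes back to the route at primary alcohol 30.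

Further compounds

F1 | step 13 | (3S,4S,1E)-1-[3-(allyloxy)]-substituted relay carbinol: 4-(Hep-oxy)-5-(tert-butyldiphenylsilyloxy)-3-methyl-1-[(allyloxy)methyl]pent-1-en-3-ol | C=CC[C@H](OCc1ccccc1)C[C@H](O[C@H]([C@@](C)(O)/C=C/COCC=C)CO[Si](c2ccccc2)(c3ccccc3)C(C)(C)C)COCc4ccc(OC)cc4
F2 | step 22 | 4,5-didehydro analogue of 19 (triethylsilyl ether of 17) | CC(C)(C)[Si](c1ccccc1)(c2ccccc2)OC[C@@H]3O[C@H](COCc4ccc(OC)cc4)C[C@@H](OCc5ccccc5)C/C=C\[C@]3(C)O[Si](CC)(CC)CC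
F3 | step 22 | 4,5-didehydro analogue of 20 (C10 alcohol) | CC(C)(C)[Si](c1ccccc1)(c2ccccc2)OC[C@@H]3O[C@H](CO)C[C@@H](OCc4ccccc4)C/C=C\[C@]3(C)O[Si](CC)(CC)CC
F4 | step 22 | 4,5-didehydro analogue of 21 (C10 aldehyde) | CC(C)(C)[Si](c1ccccc1)(c2ccccc2)OC[C@@H]3O[C@H](C=O)C[C@@H](OCc4ccccc4)C/C=C\[C@]3(C)O[Si](CC)(CC)CC
F5 | step 22 | 4,5-didehydro analogue of 22 (enal) | CC(C)(C)[Si](c1ccccc1)(c2ccccc2)OC[C@@H]3O[C@H](/C=C(\C)C=O)C[C@@H](OCc4ccccc4)C/C=C\[C@]3(C)O[Si](CC)(CC)CC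
F6 | step 22 | 4,5-didehydro analogue of 23 (diene) | CC(C)(C)[Si](c1ccccc1)(c2ccccc2)OC[C@@H]3O[C@H](/C=C(\C)C=C)C[C@@H](OCc4ccccc4)C/C=C\[C@]3(C)O[Si](CC)(CC)CC
F7 | step 22 | 4,5-didehydro analogue of 24 (diol) | OC[C@@H]1O[C@H](/C=C(\C)C=C)C[C@@H](OCc2ccccc2)C/C=C\[C@]1(C)O
F8 | step 22 | 4,5-didehydro analogue of 25 (C1 aldehyde) | O=C[C@@H]1O[C@H](/C=C(\C)C=C)C[C@@H](OCc2ccccc2)C/C=C\[C@]1(C)O
F9 | step 22 | 4,5-didehydro analogue of 26 (enone) | CC(=O)/C=C/[C@@H]1O[C@H](/C=C(\C)C=C)C[C@@H](OCc2ccccc2)C/C=C\[C@]1(C)O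
F10 | step 22 | 4,5-didehydro analogue of 27 (cycloadduct with Z-C4=C5) | O(Cc1ccccc1)[C@H]2C/C=C\[C@](C)(O)[C@H]3O[C@@H](C2)[C@@H]4C(C)=CC[C@@H](C(C)=O)[C@H]34
F11 | step 24 | enol triflate of 27 (C14 bears C(=CH2)OSO2CF3) | O(Cc1ccccc1)[C@H]2CCC[C@](C)(O)[C@H]3O[C@@H](C2)[C@@H]4C(C)=CC[C@@H](C(=C)OS(=O)(=O)C(F)(F)F)[C@H]34
F12 | step 24 | methyl 2-(C14-yl)acrylate (C14 bears C(=CH2)CO2CH3) | O(Cc1ccccc1)[C@H]2CCC[C@](C)(O)[C@H]3O[C@@H](C2)[C@@H]4C(C)=CC[C@@H](C(=C)C(=O)OC)[C@H]34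
F13 | step 24 | 2-(C14-yl)prop-2-en-1-ol (C14 bears C(=CH2)CH2OH) | O(Cc1ccccc1)[C@H]2CCC[C@](C)(O)[C@H]3O[C@@H](C2)[C@@H]4C(C)=CC[C@@H](C(=C)CO)[C@H]34
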